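**Retrosynthetic overview**
- The E-propenyl group at C5 is traced back to a C5 aldehyde and then to a C5 methyl ester, and the ring C phenol is carried as a pivalate.
- Ring B (O1–C2–C3–C3a–C7a) is the only ring made. It is cut at C3–C3a and O1–C7a and formed in a single palladium/norbornene annulation.
- Feature the strategy rests on: O1, C2 and C3, with the ring C aryl on C2 and the methyl on C3, are the three ring atoms of a cis-1-aryl-2-methyloxirane. C7a and C3a are the ipso and ortho carbons of a 4-iodo-3-methoxybenzoate, whose methoxy group (the future C7–OMe) blocks the other ortho site. Inversion at C3 with retention at C2 turns the cis epoxide into the trans-2,3 product.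
- The cis epoxide comes from a Z-propenylarene by (salen)MnCl-catalysed epoxidation, and the Z-alkene from pivaloylated 3-hydroxy-4,5-dimethoxybenzaldehyde by Wittig olefination.
- Ring order: rings A and C are bought intact; ring B is closed in step 4.

Key step: step 4

Remark: ring A is the benzo ring, ring B the dihydrofuran and ring C the 2-aryl group, with benzofuran numbering. The (R,R)-enantiomer of the salen catalyst is assumed to give the (2R,3S)-epoxide, by analogy with cis-β-methylstyrene; if the opposite sense is found, the (S,S)-catalyst is used instead.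

**Route**

Step 1
Reactants: 1 3-hydroxy-4,5-dimethoxybenzaldehyde
Product: 2 5-formyl-2,3-dimethoxyphenyl 2,2-dimethylpropanoate
Conditions: t-BuCOCl (1.2 equiv), Et3N (1.5 equiv), DMAP (5 mol %), CH2Cl2, 0 °C to rt
Reagents that add atoms: pivaloyl chloride, CC(C)(C)C(Cl)=O
Why: DMAP-catalysed acylation (esterification) of the only nucleophile, the phenol, should be clean, and the hindered, electron-withdrawing pivalate masks the acidic OH for the ylide step, should withstand buffered bleach and carbonate base, and lowers the donor power of ring C.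

Step 2
Reactants: 2 5-formyl-2,3-dimethoxyphenyl 2,2-dimethylpropanoate; 3 ethyltriphenylphosphonium bromide
Product: 5 2,3-dimethoxy-5-[(1Z)-prop-1-en-1-yl]phenyl 2,2-dimethylpropanoate, via ethylidenetriphenylphosphorane 4 (not isolated)
Conditions: 3 (1.15 equiv), NaN(SiMe3)2 (1.1 equiv), THF, 0 °C; then 2, −78 °C to rt; chromatography on AgNO3-impregnated silica
Reagents that add atoms: none
Why: Wittig olefination with the non-stabilised ethylidene ylide under lithium-free conditions runs under kinetic control through the cis-oxaphosphetane and should give mainly the Z-alkene, the aldehyde being far more electrophilic than the hindered pivalate at −78 °C; residual E-isomer is to be removed on the silver-doped silica.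

Step 3
Reactants: 5 2,3-dimethoxy-5-[(1Z)-prop-1-en-1-yl]phenyl 2,2-dimethylpropanoate
Product: 6 2,3-dimethoxy-5-[(2R,3S)-3-methyloxiran-2-yl]phenyl 2,2-dimethylpropanoate (cis-epoxide)
Conditions: (R,R)-N,N'-bis(3,5-di-tert-butylsalicylidene)-1,2-cyclohexanediaminomanganese chloride, (R,R)-(salen)MnCl (5 mol %), 4-phenylpyridine N-oxide (25 mol %), aq. NaOCl buffered to pH 11.3, CH2Cl2, 0 °C; Et3N-deactivated silica
Reagents that add atoms: sodium hypochlorite, [Na+].[O-]Cl
Why: Jacobsen–Katsuki epoxidation, for which cis-1-arylpropenes are privileged substrates: the oxo-manganese salen species delivers oxygen to one alkene face in a side-on approach over the chiral diamine backbone, so the catalyst enantiomer sets both oxirane carbons together (2R,3S expected with the (R,R)-catalyst), the N-oxide co-ligand should curb leakage to the trans-epoxide, and the pivalate should survive the cold biphasic bleach.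

Step 4
Reactants: 6 2,3-dimethoxy-5-[(2R,3S)-3-methyloxiran-2-yl]phenyl 2,2-dimethylpropanoate; 7 methyl 4-iodo-3-methoxybenzoate
Product: 8 methyl (2S,3S)-2-[3-(2,2-dimethylpropanoyloxy)-4,5-dimethoxyphenyl]-7-methoxy-3-methyl-2,3-dihydro-1-benzofuran-5-carboxylate (trans)
Conditions: Pd(OAc)2 (10 mol %), XPhos (20 mol %), norbornene (1.0 equiv), Cs2CO3 (2.0 equiv), 6 (1.5 equiv), 1,4-dioxane, 90 °C
Reagents that add atoms: none
Why: Proposed new method: oxidative addition of 7 to zerovalent palladium, norbornene insertion and ortho C–H palladation at the future C3a (the other ortho site carries the methoxy group) should give the aryl–norbornyl palladacycle, whose divalent palladium opens 6 by SN2-type oxidative addition at the methyl-bearing carbon with inversion, reaching tetravalent palladium, after which C(sp2)–C(sp3) reductive elimination forms C3–C3a with retention. C3 is therefore set by the 3S centre of the epoxide through one inversion, while C2 keeps its C–O bond and its configuration, which turns the cis epoxide into the trans (2S,3S) product. Norbornene is then extruded by β-carbon elimination, and the six-membered aryl palladium alkoxide closes ring B by C(aryl)–O reductive elimination at C7a, a five-membered ring closure that the bulky biarylphosphine should favour over β-hydride loss from the alkoxide. The closest known reaction type is the palladium/norbornene (Catellani) ortho-alkylation and ipso-etherification of aryl iodides with terminal epoxides to 2,3-dihydrobenzofurans, which follows the same sequence at a CH2 terminus. The step needs attack at the CH(CH3) carbon and not at the benzylic one: the bulky, soft palladacycle should prefer the carbon flanked by methyl over the one flanked by the trisubstituted aryl, the base-only medium offers no SN1-type benzylic ionisation, and the pivaloyloxy group lowers the donor power of ring C. Use of a 2,3-disubstituted aryl epoxide in this annulation is not established, so the risk of the route sits here.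

Step 5
Reactants: 8 methyl (2S,3S)-2-[3-(2,2-dimethylpropanoyloxy)-4,5-dimethoxyphenyl]-7-methoxy-3-methyl-2,3-dihydro-1-benzofuran-5-carboxylate
Product: 9 5-[(2S,3S)-5-(hydroxymethyl)-7-methoxy-3-methyl-2,3-dihydro-1-benzofuran-2-yl]-2,3-dimethoxyphenol
Conditions: i-Bu2AlH (DIBAL-H, 6 equiv), CH2Cl2, −78 to 0 °C; aq. potassium sodium tartrate
Reagents that add atoms: none
Why: Hydride reduction with DIBAL-H converts the methyl ester into the primary benzylic alcohol and cleaves the aryl pivalate to the phenol and neopentyl alcohol, while C2 and C3 carry no acidic or reducible function and should be untouched.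

Step 6
Reactants: 9 5-[(2S,3S)-5-(hydroxymethyl)-7-methoxy-3-methyl-2,3-dihydro-1-benzofuran-2-yl]-2,3-dimethoxyphenol
Product: 10 (2S,3S)-2-(3-hydroxy-4,5-dimethoxyphenyl)-7-methoxy-3-methyl-2,3-dihydro-1-benzofuran-5-carbaldehyde
Conditions: activated MnO2 (15 equiv), CH2Cl2, rt
Reagents that add atoms: none
Why: Heterogeneous MnO2 oxidation is selective for benzylic alcohols and stops at the aldehyde; the phenol on ring C is not benzylic-activated and should be left alone under these neutral conditions, and neither stereocentre is enolisable.

Step 7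
Reactants: 10 (2S,3S)-2-(3-hydroxy-4,5-dimethoxyphenyl)-7-methoxy-3-methyl-2,3-dihydro-1-benzofuran-5-carbaldehyde; 11 5-(ethylsulfonyl)-1-phenyl-1H-tetrazole
Product: 12 2,3-dimethoxy-5-[(2S,3S)-7-methoxy-3-methyl-5-[(1E)-prop-1-en-1-yl]-2,3-dihydro-1-benzofuran-2-yl]phenol (target)
Conditions: 11 (1.4 equiv), KN(SiMe3)2 (2.5 equiv), DME, −60 °C; then 10, −60 °C to rt; aq. NH4Cl
Reagents that add atoms: none
Why: Julia–Kocienski olefination: the metalated phenyltetrazolyl sulfone adds to the aryl aldehyde, and Smiles rearrangement followed by anti-elimination of SO2 and the tetrazolone should deliver the E-propenyl group, the first equivalent of base being taken up by the phenol, which is set free again on work-up, and C2–H and C3–H being too weakly acidic to epimerise at low temperature.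

**Compound list**
1 | 3-hydroxy-4,5-dimethoxybenzaldehyde | O=Cc1cc(O)c(OC)c(OC)c1 | starting material
2 | 5-formyl-2,3-dimethoxyphenyl 2,2-dimethylpropanoate | O=Cc1cc(OC(=O)C(C)(C)C)c(OC)c(OC)c1 | intermediate
3 | ethyltriphenylphosphonium bromide | CC[P+](c1ccccc1)(c1ccccc1)c1ccccc1.[Br-] | starting material
4 | ethylidenetriphenylphosphorane | CC=P(c1ccccc1)(c1ccccc1)c1ccccc1 | intermediate
5 | 2,3-dimethoxy-5-[(1Z)-prop-1-en-1-yl]phenyl 2,2-dimethylpropanoate | C/C=C\c1cc(OC(=O)C(C)(C)C)c(OC)c(OC)c1 | intermediate
6 | 2,3-dimethoxy-5-[(2R,3S)-3-methyloxiran-2-yl]phenyl 2,2-dimethylpropanoate | C[C@H]1[C@@H](c2cc(OC(=O)C(C)(C)C)c(OC)c(OC)c2)O1 | intermediate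
7 | methyl 4-iodo-3-methoxybenzoate | COC(=O)c1ccc(I)c(OC)c1 | starting material
8 | methyl (2S,3S)-2-[3-(2,2-dimethylpropanoyloxy)-4,5-dimethoxyphenyl]-7-methoxy-3-methyl-2,3-dihydro-1-benzofuran-5-carboxylate | COC(=O)c1cc(OC)c2c(c1)[C@H](C)[C@@H](c1cc(OC(=O)C(C)(C)C)c(OC)c(OC)c1)O2 | intermediate
9 | 5-[(2S,3S)-5-(hydroxymethyl)-7-methoxy-3-methyl-2,3-dihydro-1-benzofuran-2-yl]-2,3-dimethoxyphenol | OCc1cc(OC)c2c(c1)[C@H](C)[C@@H](c1cc(O)c(OC)c(OC)c1)O2 | intermediate
10 | (2S,3S)-2-(3-hydroxy-4,5-dimethoxyphenyl)-7-methoxy-3-methyl-2,3-dihydro-1-benzofuran-5-carbaldehyde | O=Cc1cc(OC)c2c(c1)[C@H](C)[C@@H](c1cc(O)c(OC)c(OC)c1)O2 | intermediate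
11 | 5-(ethylsulfonyl)-1-phenyl-1H-tetrazole | CCS(=O)(=O)c1nnnn1-c1ccccc1 | starting material
12 | 2,3-dimethoxy-5-[(2S,3S)-7-methoxy-3-methyl-5-[(1E)-prop-1-en-1-yl]-2,3-dihydro-1-benzofuran-2-yl]phenol | C/C=C/c1cc(OC)c2c(c1)[C@H](C)[C@@H](c1cc(O)c(OC)c(OC)c1)O2 | target

Total step count: 7. Longest linear sequence: 7 steps (1 to 12; the aryl iodide 7 is purchased).

**Steps most likely to fail**

1. Step 4 (palladium/norbornene annulation). Several processes may go wrong:
- The palladacycle may open the internal epoxide too slowly, so that the aryl iodide is consumed in biaryl or benzocyclobutene pathways.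
- Opening may occur at the benzylic carbon.
- Palladium may isomerise the epoxide to a ketone.
- Iodide may pre-open the epoxide, and the resulting double inversion would erode the trans relationship.

Fallback by known chemistry, setting out from aldehyde 2 and returning at 8. Wittig homologation of 2 with (triphenylphosphoranylidene)acetaldehyde (toluene, 80 °C) should give (2E)-3-[3-(2,2-dimethylpropanoyloxy)-4,5-dimethoxyphenyl]prop-2-enal F1. Luche reduction (NaBH4, CeCl3·7H2O, MeOH, 0 °C) should give 5-[(1E)-3-hydroxyprop-1-en-1-yl]-2,3-dimethoxyphenyl 2,2-dimethylpropanoate F2. Methyl chloroformate and pyridine in CH2Cl2 should then give 5-[(1E)-3-(methoxycarbonyloxy)prop-1-en-1-yl]-2,3-dimethoxyphenyl 2,2-dimethylpropanoate F3. Iridium-catalysed asymmetric allylic etherification of F3 ([Ir(cod)Cl]2, a chiral binaphthol-derived phosphoramidite of the enantiomeric series that leads to the S-ether, THF, 50 °C) with the lithium phenoxide of purchased methyl 4-hydroxy-3-iodo-5-methoxybenzoate F4 should set C2 in the branched ether methyl 4-{[(1S)-1-[3-(2,2-dimethylpropanoyloxy)-4,5-dimethoxyphenyl]prop-2-en-1-yl]oxy}-3-iodo-5-methoxybenzoate F5. Tin hydride radical cyclisation (Bu3SnH, AIBN, toluene, 80 °C) then closes ring B: the aryl radical at the future C3a adds 5-exo to the internal vinyl carbon to form C3–C3a, and the primary radical is reduced to the C3 methyl. The chair-like transition state with the ring C aryl pseudo-equatorial should favour the 2,3-trans isomer 8, the cis isomer being removed by chromatography. The route continues from 8 at step 5.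

2. Step 3 (salen-manganese epoxidation). Oxygen transfer is stepwise, so rotation about the former C=C bond before ring closure may leak trans-epoxide, and the facial selectivity may be incomplete. Trans-epoxide would carry through step 4 to the 2,3-cis series.

Fallback, from 5 to 6, with no new compounds: Shi epoxidation with the carbohydrate-derived oxazolidinone-fused ketone designed for cis-alkenes (KHSO5 as the triple salt 2KHSO5·KHSO4·K2SO4, K2CO3, buffered dimethoxymethane/MeCN/water, −10 °C). The ketone enantiomer is chosen for the (2R,3S) series. Oxygen is delivered by a chiral dioxirane in a concerted step, so the cis geometry is transferred stereospecifically and the leakage pathway is closed.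

3. Step 2 (Z-selective Wittig). With an aryl aldehyde the oxaphosphetane may partly equilibrate (stereochemical drift), giving too much E-alkene. That isomer would end as the wrong diastereomer after steps 3 and 4.

Fallback, setting out from 2 and returning at 5. Stork–Zhao olefination of 2 with (iodomethyl)triphenylphosphonium iodide and NaN(SiMe3)2 (THF/DMPU, −78 °C) should give the Z-vinyl iodide 5-[(Z)-2-iodoethenyl]-2,3-dimethoxyphenyl 2,2-dimethylpropanoate F6 with high Z selectivity. Negishi coupling with MeZnCl and Pd(PPh3)4 (THF, rt) replaces iodine by methyl with retention of the double-bond geometry and should leave the pivalate intact, giving 5.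

**Further compounds**
F1 | step 4 | (2E)-3-[3-(2,2-dimethylpropanoyloxy)-4,5-dimethoxyphenyl]prop-2-enal | O=C/C=C/c1cc(OC(=O)C(C)(C)C)c(OC)c(OC)c1
F2 | step 4 | 5-[(1E)-3-hydroxyprop-1-en-1-yl]-2,3-dimethoxyphenyl 2,2-dimethylpropanoate | OC/C=C/c1cc(OC(=O)C(C)(C)C)c(OC)c(OC)c1
F3 | step 4 | 5-[(1E)-3-(methoxycarbonyloxy)prop-1-en-1-yl]-2,3-dimethoxyphenyl 2,2-dimethylpropanoate | COC(=O)OC/C=C/c1cc(OC(=O)C(C)(C)C)c(OC)c(OC)c1
F4 | step 4 | methyl 4-hydroxy-3-iodo-5-methoxybenzoate (purchased) | COC(=O)c1cc(I)c(O)c(OC)c1
F5 | step 4 | methyl 4-{[(1S)-1-[3-(2,2-dimethylpropanoyloxy)-4,5-dimethoxyphenyl]prop-2-en-1-yl]oxy}-3-iodo-5-methoxybenzoate | COC(=O)c1cc(OC)c(O[C@@H](C=C)c2cc(OC(=O)C(C)(C)C)c(OC)c(OC)c2)c(I)c1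
F0 | step 3 | none | none
F6 | step 2 | 5-[(Z)-2-iodoethenyl]-2,3-dimethoxyphenyl 2,2-dimethylpropanoate | I/C=C\c1cc(OC(=O)C(C)(C)C)c(OC)c(OC)c1
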